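Ring A is folded from an open chain instead of being bought as an arene. Oxygen on C8a and C7, prenyl groups on C8 and C6, the acyl carbon C4 on C4a and a bare C5 are the marks of a chain C4–C4a–C8a–C8–C7–C6–C5 with a carbonyl-level carbon at every second position. Everything therefore rests on the C4a–C5 bond. The precursor is an (S)-2-aryl-2,3-dihydropyran-4-one (ring C, with C2 set by an asymmetric hetero-Diels–Alder reaction) whose C8a carries a CH(prenyl)–CO–C(prenyl)=CH–OMe arm. One equivalent of a mild base enolises C8. In one operation ring A closes, loses methanol and appears as the fully substituted C7 phenol, without any regiochemical choice on an arene.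

Key step: step 10

Remark: atom labels (O1, C2, C3, C4, C4a, C5 to C8, C8a) follow the flavanone numbering of the target in all intermediates. "Prenyl" means 3-methylbut-2-en-1-yl, and "aryl" in the names of 12 to 16 means 4-(methoxymethoxy)-3-prenylphenyl.

Assumption: the complex formed from Ti(OiPr)4 and (S)-BINOL is taken to deliver carbon nucleophiles to the Si face of an aromatic aldehyde. If the sense proves opposite, (R)-BINOL is used and nothing else changes.

Step 1
Reactants: 1 4-hydroxybenzaldehyde; 2 prenyl bromide
Product: 3 4-hydroxy-3-prenylbenzaldehyde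
Conditions: KOH, H2O, rt
Reagents that add atoms: none
Why: Phenoxide C-alkylation in water: hydrogen bonding masks the phenoxide oxygen, so the allylic bromide is attacked in SN2 fashion by the ring carbon ortho to oxygen (the para position is blocked by the formyl group), and the O-prenyl ether formed alongside stays behind when 3 is extracted into base.

Step 2
Reactants: 3 4-hydroxy-3-prenylbenzaldehyde
Product: 4 4-(methoxymethoxy)-3-prenylbenzaldehyde
Conditions: MOMCl, K2CO3, acetone, 0 °C to rt
Reagents that add atoms: chloromethyl methyl ether, COCCl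
Why: Williamson-type O-alkylation of the phenoxide with a reactive α-chloro ether; the acetal formed withstands the amide base, the silyl triflate at low temperature and the palladium salt used later, and it keeps the 4'-oxygen from opening ring C through a quinone methide.

Step 3
Reactants: 4 4-(methoxymethoxy)-3-prenylbenzaldehyde; 5 (E)-1-methoxy-3-(trimethylsilyloxy)buta-1,3-diene
Product: 7 (S)-2-[4-(methoxymethoxy)-3-prenylphenyl]-2,3-dihydro-4H-pyran-4-one, via silylated aldol adduct 6 (not isolated)
Conditions: (S)-BINOL (20 mol %), Ti(OiPr)4 (10 mol %), 4 Å MS, Et2O, −20 °C; then cat. TFA, CH2Cl2, 0 °C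
Reagents that add atoms: none
Why: Catalytic asymmetric hetero-Diels–Alder reaction in its stepwise Mukaiyama-aldol form: the complex of Ti(OiPr)4 and (S)-BINOL shields the Re face of the bound aldehyde, so the diene terminus adds to the Si face and sets C2 as S, and a trace of acid then closes ring C with loss of the methoxy and silyl groups.

Step 4
Reactants: 8 dimethyl 1,3-acetonedicarboxylate; 2 prenyl bromide (2 equiv)
Product: 9 dimethyl 2,4-diprenyl-3-oxopentanedioate (mixture of diastereomers)
Conditions: K2CO3, acetone, reflux
Reagents that add atoms: none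
Why: Double alkylation of a bis-β-keto ester: after the first SN2 reaction the unsubstituted methylene is the more acidic and less hindered site, so the second prenyl group goes to the other side of the ketone.

Step 5
Reactants: 9 dimethyl 2,4-diprenyl-3-oxopentanedioate
Product: 10 2,10-dimethylundeca-2,9-dien-6-one (1,3-diprenylacetone)
Conditions: LiCl, H2O, DMSO, 140 °C
Reagents that add atoms: none
Why: Krapcho dealkoxycarbonylation removes both ester groups under neutral conditions, which spares the acid-sensitive trisubstituted alkenes, and the stereocentres of 9 disappear.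

Step 6
Reactants: 10 1,3-diprenylacetone
Product: 11 6-(tert-butyldimethylsilyloxy)-2,10-dimethylundeca-2,5,9-triene (E/Z mixture at C5)
Conditions: TBSOTf, Et3N, CH2Cl2, 0 °C
Reagents that add atoms: tert-butyldimethylsilyl triflate, CC(C)(C)[Si](C)(C)OS(=O)(=O)C(F)(F)F
Why: Soft enolisation and O-silylation; the ketone is symmetrical, so only one constitutional enol silane can form, and its double-bond geometry is of no consequence.

Step 7
Reactants: 7 (S)-2-aryl-2,3-dihydro-4H-pyran-4-one; 11 enol silane of 1,3-diprenylacetone
Product: 12 (2S)-2-aryl-4-(tert-butyldimethylsilyloxy)-6-(2,10-dimethyl-6-oxoundeca-2,9-dien-5-yl)-3,6-dihydro-2H-pyran (isomers at C8a and C8)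
Conditions: TBSOTf (20 mol %), 2,6-di-tert-butylpyridine (10 mol %), CH2Cl2, −78 °C; Et3N quench
Reagents that add atoms: none
Why: Mukaiyama–Michael addition with silyl transfer: the silyl triflate turns the enone of 7 into a 4-silyloxy oxocarbenium ion, the enol silane attacks C8a through its C8 carbon, and the silyl group released from the C7 oxygen restarts the cycle, which leaves the ring ketone masked as the regiodefined C4=C4a enol silane, while the new centres at C8a and C8 are erased later and no base touches C3.

Step 8
Reactants: 12 Michael adduct with masked ring ketone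
Product: 14 (2S)-2-aryl-4-(tert-butyldimethylsilyloxy)-6-[(7E)-7-(methoxymethylidene)-2,10-dimethyl-6-oxoundeca-2,9-dien-5-yl]-3,6-dihydro-2H-pyran, via potassium hydroxymethylene enolate 13 (not isolated)
Conditions: KN(SiMe3)2, THF, −78 °C; HCO2CH2CF3; then Me2SO4, −78 °C to rt
Reagents that add atoms: 2,2,2-trifluoroethyl formate, O=COCC(F)(F)F; dimethyl sulfate, COS(=O)(=O)OC
Why: Kinetic crossed Claisen formylation followed by O-alkylation of the β-keto aldehyde enolate: the bulky amide takes a hydrogen from the C6 methylene and not from the hindered C8 methine, the ring ketone is hidden as its enol silane so that C3 is not acidic and ring C cannot open, and the hard methylating agent attacks the potassium enolate on oxygen (either geometry at C5=C6 would serve later).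

Step 9
Reactants: 14 methoxymethylene ketone with masked ring ketone
Product: 15 (2S)-2-aryl-6-[(7E)-7-(methoxymethylidene)-2,10-dimethyl-6-oxoundeca-2,9-dien-5-yl]-2,3-dihydro-4H-pyran-4-one (both C8 epimers)
Conditions: Pd(OAc)2 (1.1 equiv), MeCN, rt
Reagents that add atoms: none
Why: Saegusa–Ito oxidation: divalent palladium replaces silicon, binds C4a and leaves by syn β-hydride elimination with the only β-hydrogen available, that on C8a, which restores the C4a=C8a enone under essentially neutral conditions and so delivers the base-sensitive precursor without enolising C8.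

Step 10
Reactants: 15 (S)-dihydropyranone with the masked diketoaldehyde arm
Product: 17 (S)-7-hydroxy-4'-(methoxymethoxy)-6,8,3'-triprenylflavanone, via methoxy dihydroarene 16 (not isolated)
Conditions: DBU (1.05 equiv), MeCN (0.02 M), 0 °C to rt; then aq. citric acid
Reagents that add atoms: none
Why: DBU removes only the C8 hydrogen, which is flanked by the C7 ketone and the vinylogous ester of ring C, the charge of the extended enolate reaches C4a, C4a adds to the methoxymethylene carbon C5 to make the C4a–C5 bond and ring A, and 16 expels methanol and tautomerises to the C7 phenol. The closest known reaction types are the biomimetic aldol-type cycloaromatisation of masked poly-β-carbonyl chains to resorcinol derivatives and the base-induced benzannulation of alkoxymethylene ketones by stabilised carbanions. Ring A closes in the 6-endo-trig addition–elimination mode, which can equally be read as a six-electron electrocyclisation of the C4a=C8a–C8=C7–C6=C5 trienolate, and the geometry at C5=C6 is irrelevant because C5 is the ring terminus. The centres made at C4a and C5 vanish on aromatisation, so no new stereocentre has to be controlled and both C8 epimers converge. The selectivity needed is attack through C4a: C8 or O7 would give a four-membered ring and O4 an eight-membered one, O1 is tied up in ring C so that no γ-pyrone can form, and the loss of methanol to an arene cannot be reversed. C2 is safe because the C3 hydrogens are many pK units beyond the reach of DBU, both 15 and 17 sit in the flask as anions, the phenol formed consumes the single equivalent of base, and the blocked 4'-oxygen cannot open ring C.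

Step 11
Reactants: 17 (S)-flavanone 4'-methoxymethyl ether
Product: 18 (S)-7,4'-dihydroxy-6,8,3'-triprenylflavanone (target)
Conditions: HCl (1.25 M in MeOH), MeOH, 0 °C to rt
Reagents that add atoms: none
Why: Acid-catalysed transacetalisation (methanolysis of the aryl methoxymethyl ether): the acetal carbon is passed on to methanol as dimethoxymethane, and dilute acid at or below room temperature is too mild to add the ortho phenols to the prenyl double bonds or to ionise the C2–O1 bond.

Compound list
1 | 4-hydroxybenzaldehyde | O=Cc1ccc(O)cc1 | starting material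
2 | prenyl bromide | CC(C)=CCBr | starting material
3 | 4-hydroxy-3-prenylbenzaldehyde | CC(C)=CCc1cc(C=O)ccc1O | intermediate
4 | 4-(methoxymethoxy)-3-prenylbenzaldehyde | COCOc1ccc(C=O)cc1CC=C(C)C | intermediate
5 | (E)-1-methoxy-3-(trimethylsilyloxy)buta-1,3-diene | CO/C=C/C(=C)O[Si](C)(C)C | starting material
6 | (S,E)-1-methoxy-5-[4-(methoxymethoxy)-3-prenylphenyl]-5-(trimethylsilyloxy)pent-1-en-3-one | CO/C=C/C(=O)C[C@H](O[Si](C)(C)C)c1ccc(OCOC)c(CC=C(C)C)c1 | intermediate
7 | (S)-2-[4-(methoxymethoxy)-3-prenylphenyl]-2,3-dihydro-4H-pyran-4-one | O=C1C[C@@H](c2ccc(OCOC)c(CC=C(C)C)c2)OC=C1 | intermediate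
8 | dimethyl 1,3-acetonedicarboxylate | COC(=O)CC(=O)CC(=O)OC | starting material
9 | dimethyl 2,4-diprenyl-3-oxopentanedioate | COC(=O)C(CC=C(C)C)C(=O)C(CC=C(C)C)C(=O)OC | intermediate
10 | 2,10-dimethylundeca-2,9-dien-6-one (1,3-diprenylacetone) | CC(C)=CCCC(=O)CCC=C(C)C | intermediate
11 | 6-(tert-butyldimethylsilyloxy)-2,10-dimethylundeca-2,5,9-triene | CC(C)=CCC=C(CCC=C(C)C)O[Si](C)(C)C(C)(C)C | intermediate
12 | Michael adduct, ring ketone masked as C4=C4a enol silane, S at C2 | CC(C)=CCCC(=O)C(CC=C(C)C)C1C=C(O[Si](C)(C)C(C)(C)C)C[C@@H](c2ccc(OCOC)c(CC=C(C)C)c2)O1 | intermediate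
13 | potassium enolate of the C6-formyl derivative of 12 | [K+].[O-]C=C(CC=C(C)C)C(=O)C(CC=C(C)C)C1C=C(O[Si](C)(C)C(C)(C)C)C[C@@H](c2ccc(OCOC)c(CC=C(C)C)c2)O1 | intermediate
14 | (E)-methoxymethylene ketone with masked ring ketone, S at C2 | CO/C=C(\CC=C(C)C)C(=O)C(CC=C(C)C)C1C=C(O[Si](C)(C)C(C)(C)C)C[C@@H](c2ccc(OCOC)c(CC=C(C)C)c2)O1 | intermediate
15 | (S)-2-aryl-6-(masked diketoaldehyde)-2,3-dihydropyran-4-one, both C8 epimers | CO/C=C(\CC=C(C)C)C(=O)C(CC=C(C)C)C1=CC(=O)C[C@@H](c2ccc(OCOC)c(CC=C(C)C)c2)O1 | intermediate
16 | 7-hydroxy-5-methoxy-4a,5-dihydro form of 17 (present as its enolate) | COC1C(CC=C(C)C)=C(O)C(CC=C(C)C)=C2O[C@H](c3ccc(OCOC)c(CC=C(C)C)c3)CC(=O)C12 | intermediate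
17 | (S)-7-hydroxy-4'-(methoxymethoxy)-6,8,3'-triprenylflavanone | CC(C)=CCc1cc([C@@H]2CC(=O)c3cc(CC=C(C)C)c(O)c(CC=C(C)C)c3O2)ccc1OCOC | intermediate
18 | (S)-7,4'-dihydroxy-6,8,3'-triprenylflavanone | CC(C)=CCc1cc([C@@H]2CC(=O)c3cc(CC=C(C)C)c(O)c(CC=C(C)C)c3O2)ccc1O | target

Total number of steps: 11. Longest linear sequence: 8 steps (1, 2, 3, 7, 8, 9, 10, 11).

Steps most likely to fail

Step 10. The anion may be too well stabilised and too crowded to fold. Intermolecular Michael addition, or slow loss of configuration at C2 on long exposure to base, could then overtake ring closure. The fallback replaces the anionic closure by a neutral pericyclic one and sets out from 15. TBSOTf and Et3N in CH2Cl2 at −78 °C trap the C7 enol as the silyl trienol ether F1. Heating in toluene closes the C4a=C8a–C8=C7–C6=C5 hexatriene by a thermal six-electron electrocyclisation, and loss of methanol gives the 7-O-silyl flavanone F2. Bu4NF buffered with AcOH removes the silyl group, and the route is rejoined at 17.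

Step 8. Deprotonation at C8 followed by β-elimination of the ring oxygen, or methylation on carbon instead of oxygen, would erode the material. The fallback avoids a metal enolate and sets out from 12. tert-Butoxybis(dimethylamino)methane in toluene at 80 °C condenses only where two α-hydrogens allow loss of amine, that is at C6, and gives the enaminone F3. Aqueous NaOH in THF exchanges the amine for hydroxide, and careful neutralisation gives the hydroxymethylene ketone F4. Me2SO4 with K2CO3 in acetone then leads back to 14.

Step 9. Three processes may stop the dehydrogenation: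
- protodesilylation of the enol silane by the acetic acid formed;
- β-alkoxide instead of β-hydride elimination, which would open ring C;
- binding of palladium by the three trisubstituted alkenes.

The fallback is a selenoxide elimination and sets out from 14. PhSeCl in CH2Cl2 at −78 °C should react with the enol silane faster than with the alkenes and give the α-phenylselanyl ketone F5. H2O2 and pyridine at 0 °C form the selenoxide F6, which undergoes syn elimination with the C8a hydrogen below room temperature. The route is rejoined at 15.

Further compounds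
F1 | step 10 | silyl trienol ether (7-O-TBS enol ether of 15) | CO/C=C(\CC=C(C)C)C(O[Si](C)(C)C(C)(C)C)=C(CC=C(C)C)C1=CC(=O)C[C@@H](c2ccc(OCOC)c(CC=C(C)C)c2)O1
F2 | step 10 | 7-O-silyl flavanone (7-O-TBS ether of 17) | CC(C)=CCc1cc([C@@H]2CC(=O)c3cc(CC=C(C)C)c(O[Si](C)(C)C(C)(C)C)c(CC=C(C)C)c3O2)ccc1OCOC
F3 | step 8 | enaminone (dimethylaminomethylene analogue of 14) | CN(C)/C=C(\CC=C(C)C)C(=O)C(CC=C(C)C)C1C=C(O[Si](C)(C)C(C)(C)C)C[C@@H](c2ccc(OCOC)c(CC=C(C)C)c2)O1
F4 | step 8 | hydroxymethylene ketone (free enol of 13) | OC=C(CC=C(C)C)C(=O)C(CC=C(C)C)C1C=C(O[Si](C)(C)C(C)(C)C)C[C@@H](c2ccc(OCOC)c(CC=C(C)C)c2)O1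
F5 | step 9 | α-phenylselanyl ketone (selenium on C4a) | CO/C=C(\CC=C(C)C)C(=O)C(CC=C(C)C)C1O[C@H](c2ccc(OCOC)c(CC=C(C)C)c2)CC(=O)C1[Se]c3ccccc3
F6 | step 9 | selenoxide of F5 | CO/C=C(\CC=C(C)C)C(=O)C(CC=C(C)C)C1O[C@H](c2ccc(OCOC)c(CC=C(C)C)c2)CC(=O)C1[Se](=O)c3ccccc3
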